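**Retrosynthetic overview**
1. The tetramic acid is closed last by Lacey–Dieckmann cyclisation of a β-keto amide made from the decalin β-keto thioester 20 and methyl L-threoninate 21 (both heterocycle stereocentres are bought).
2. In the decalin, the C3=C4 alkene comes from a C4 ketone (Shapiro) and the dienyl side chain from a C2 aldehyde (Wittig), both after the key step.
3. Key step: intramolecular Diels–Alder reaction of the 1,7,9-decatrien-3-one 10 forms rings A and B together. Ring B is the cycloadduct ring, so the axial C6 methyl comes from the E,E-diene, C8a from the chair-like tether and C4a from equilibration.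
4. The tether stereocentres C1 (quaternary) and C2 come from lactone 5: (R)-epichlorohydrin plus di-tert-butyl malonate, cuprate opening, then trans-methylation.
5. Ring order: cyclopropane-lactone template (step 1, opened in steps 2 and 7), rings A and B in one step (step 8), pyrrolidine-2,4-dione ring last (step 17).

Assumption: decalin atoms are numbered as in naphthalene (C1 quaternary, C2 dienyl, C4a/C8a ring fusion, C6 methyl), and 1 reacts at the epoxide carbon first, as it does with diethyl malonate.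

**Step 1**
Reactants: 1 (R)-epichlorohydrin; 2 di-tert-butyl malonate
Product: 3 tert-butyl (1R,5R)-2-oxo-3-oxabicyclo[3.1.0]hexane-1-carboxylate
Conditions: t-BuOK (1.2 equiv), t-BuOH, 25 → 80 °C
Reagents that add atoms: none
Why: Tandem malonate alkylation in which the enolate opens the epoxide at CH2, the alkoxide closes a new epoxide with loss of chloride, the second enolate closes the cyclopropane by intramolecular SN2 with inversion at the carbon bought in 1, and the cis CH2O– group lactonises, so C5 comes from 1 and C1 is fixed by the cis fusion.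

**Step 2**
Reactants: 3 tert-butyl (1R,5R)-2-oxo-3-oxabicyclo[3.1.0]hexane-1-carboxylate
Product: 4 tert-butyl (4R)-2-oxo-4-(prop-2-en-1-yl)oxolane-3-carboxylate
Conditions: CH2=CHMgBr (1.3 equiv), CuI (10 mol %), THF, −40 → −20 °C; aq. NH4Cl
Reagents that add atoms: vinylmagnesium bromide C=C[Mg]Br
Why: Copper-catalysed homoconjugate addition of the Grignard reagent opens the doubly activated cyclopropane at its CH2 group and leaves the C4 stereocentre untouched.

**Step 3**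
Reactants: 4 tert-butyl (4R)-2-oxo-4-(prop-2-en-1-yl)oxolane-3-carboxylate
Product: 5 tert-butyl (3S,4R)-3-methyl-2-oxo-4-(prop-2-en-1-yl)oxolane-3-carboxylate
Conditions: MeI (1.5 equiv), K2CO3 (1.5 equiv), acetone, 25 °C
Reagents that add atoms: iodomethane CI
Why: C-Alkylation of the malonate-type lactone enolate, in which iodomethane attacks the planar enolate anti to the C4 allyl group and so sets the quaternary centre with methyl trans to allyl.

**Step 4**
Reactants: 5 tert-butyl (3S,4R)-3-methyl-2-oxo-4-(prop-2-en-1-yl)oxolane-3-carboxylate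
Product: 6 tert-butyl (3S,4R)-3-methyl-2-oxo-4-(2-oxoethyl)oxolane-3-carboxylate
Conditions: O3, CH2Cl2/MeOH, −78 °C; then Me2S, −78 → 25 °C
Reagents that add atoms: ozone [O-][O+]=O
Why: Ozonolysis with reductive work-up cleaves the only alkene to the aldehyde without touching either stereocentre.

**Step 5**
Reactants: 6 tert-butyl (3S,4R)-3-methyl-2-oxo-4-(2-oxoethyl)oxolane-3-carboxylate
Product: 7 tert-butyl (3S,4R)-4-(2-hydroxybut-3-en-1-yl)-3-methyl-2-oxooxolane-3-carboxylate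
Conditions: CH2=CHMgBr (1.05 equiv), THF, −78 °C; aq. NH4Cl at −78 °C
Reagents that add atoms: vinylmagnesium bromide C=C[Mg]Br
Why: Grignard 1,2-addition to the aldehyde is far faster at −78 °C than attack on the lactone or the tert-butyl ester, and the new carbinol centre (formed as a mixture) is erased by oxidation in step 8.

**Step 6**
Reactants: 7 tert-butyl (3S,4R)-4-(2-hydroxybut-3-en-1-yl)-3-methyl-2-oxooxolane-3-carboxylate
Product: 8 tert-butyl (3S,4R)-2-hydroxy-4-(2-hydroxybut-3-en-1-yl)-3-methyloxolane-3-carboxylate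
Conditions: i-Bu2AlH (2.3 equiv), CH2Cl2, −78 °C
Reagents that add atoms: none
Why: Partial reduction of the γ-lactone to the lactol stops at the tetrahedral aluminate at −78 °C, while the bulky neopentyl tert-butyl ester is not reduced.

**Step 7**
Reactants: 8 tert-butyl (3S,4R)-2-hydroxy-4-(2-hydroxybut-3-en-1-yl)-3-methyloxolane-3-carboxylate
Product: 9 tert-butyl (2R,3E,5E)-2-[(2R)-1,4-dihydroxyhex-5-en-2-yl]-2-methylhepta-3,5-dienoate
Conditions: (E)-but-2-enyltriphenylphosphonium bromide (3.5 equiv), n-BuLi (3.4 equiv), THF, −78 → 25 °C; then I2 (5 mol %), CH2Cl2, daylight, 25 °C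
Reagents that add atoms: (E)-but-2-en-1-yl(triphenyl)phosphonium bromide C/C=C/C[P+](c1ccccc1)(c1ccccc1)c1ccccc1.[Br-]
Why: Wittig olefination of the open hydroxy-aldehyde form of the lactol with the semi-stabilised allylic ylide, followed by iodine-catalysed equilibration of the new double bond to E, with no epimerisation possible at the quaternary α-carbon.

**Step 8**
Reactants: 9 tert-butyl (2R,3E,5E)-2-[(2R)-1,4-dihydroxyhex-5-en-2-yl]-2-methylhepta-3,5-dienoate
Product: 12 tert-butyl (1R,2R,4aS,6S,8aS)-2-(hydroxymethyl)-1,6-dimethyl-4-oxo-1,2,3,4,4a,5,6,8a-octahydronaphthalene-1-carboxylate, via vinyl ketone 10 (not isolated), via cis-fused cycloadduct 11 (not isolated)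
Conditions: MnO2 (20 equiv), CH2Cl2, 25 °C; filter; PhMe (0.01 M), 80 °C; then DBU (0.3 equiv), 25 °C
Reagents that add atoms: none
Why: Allylic oxidation unmasks a vinyl ketone that undergoes the intramolecular Diels–Alder reaction through the chair-like tether with CH2OH and CO2t-Bu equatorial and the C1 methyl axial, so that C8a is set by the tether, the C6 methyl is placed cis to the C8a–C1 bond by suprafacial addition to the E,E-diene, and DBU equilibrates C4a of both ring-fusion isomers to the trans-fused ketone.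

**Step 9**
Reactants: 12 tert-butyl (1R,2R,4aS,6S,8aS)-2-(hydroxymethyl)-1,6-dimethyl-4-oxo-1,2,3,4,4a,5,6,8a-octahydronaphthalene-1-carboxylate
Product: 13 tert-butyl (1R,2R,4aS,6R,8aS)-2-(hydroxymethyl)-1,6-dimethyl-4-oxodecahydronaphthalene-1-carboxylate
Conditions: H2 (1 atm), Pd/C (10 %), EtOAc, 25 °C
Reagents that add atoms: none
Why: Heterogeneous catalytic hydrogenation saturates the only alkene (C7=C8) and creates no stereocentre.

**Step 10**
Reactants: 13 tert-butyl (1R,2R,4aS,6R,8aS)-2-(hydroxymethyl)-1,6-dimethyl-4-oxodecahydronaphthalene-1-carboxylate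
Product: 14 tert-butyl (1R,2R,4aS,6R,8aS)-2-formyl-1,6-dimethyl-4-oxodecahydronaphthalene-1-carboxylate
Conditions: Dess–Martin periodinane (1.3 equiv), CH2Cl2, 0 → 25 °C
Reagents that add atoms: none
Why: Dess–Martin oxidation of the primary alcohol under mild, non-basic conditions keeps the equatorial α-stereocentre C2 intact.

**Step 11**
Reactants: 14 tert-butyl (1R,2R,4aS,6R,8aS)-2-formyl-1,6-dimethyl-4-oxodecahydronaphthalene-1-carboxylate
Product: 15 tert-butyl (1S,2S,4aS,6R,8aS)-1,6-dimethyl-4-oxo-2-[(1E,3E)-penta-1,3-dien-1-yl]decahydronaphthalene-1-carboxylate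
Conditions: (E)-but-2-enyltriphenylphosphonium bromide (1.2 equiv), n-BuLi (1.15 equiv), THF, −78 → 0 °C; then I2 (5 mol %), CH2Cl2, daylight, 25 °C
Reagents that add atoms: (E)-but-2-en-1-yl(triphenyl)phosphonium bromide C/C=C/C[P+](c1ccccc1)(c1ccccc1)c1ccccc1.[Br-]
Why: Wittig olefination is chemoselective for the aldehyde over the hindered ring ketone, iodine isomerisation gives the E,E-diene, and C2 keeps its configuration (the descriptors change only because the CIP priorities change).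

**Step 12**
Reactants: 15 tert-butyl (1S,2S,4aS,6R,8aS)-1,6-dimethyl-4-oxo-2-[(1E,3E)-penta-1,3-dien-1-yl]decahydronaphthalene-1-carboxylate
Product: 16 tert-butyl (1S,2S,4aS,6R,8aS)-1,6-dimethyl-4-[2-(4-methylbenzenesulfonyl)hydrazinylidene]-2-[(1E,3E)-penta-1,3-dien-1-yl]decahydronaphthalene-1-carboxylate
Conditions: TsNHNH2 (1.2 equiv), MeOH, 50 °C
Reagents that add atoms: 4-methylbenzenesulfonohydrazide Cc1ccc(cc1)S(=O)(=O)NN
Why: Condensation of the ketone with the sulfonyl hydrazide gives the tosylhydrazone, with the trans ring fusion remaining the thermodynamic arrangement at C4a.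

**Step 13**
Reactants: 16 tert-butyl (1S,2S,4aS,6R,8aS)-1,6-dimethyl-4-[2-(4-methylbenzenesulfonyl)hydrazinylidene]-2-[(1E,3E)-penta-1,3-dien-1-yl]decahydronaphthalene-1-carboxylate
Product: 17 tert-butyl (1R,2R,4aR,6R,8aS)-1,6-dimethyl-2-[(1E,3E)-penta-1,3-dien-1-yl]-1,2,4a,5,6,7,8,8a-octahydronaphthalene-1-carboxylate
Conditions: LiN(i-Pr)2 (3.0 equiv), THF, −78 → 25 °C; H2O
Reagents that add atoms: none
Why: Shapiro reaction, in which deprotonation at N–H and at the less substituted α-CH2 (C3), loss of sulfinate and dinitrogen, and protonation on work-up place the double bond at C3=C4 without touching C4a.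

**Step 14**
Reactants: 17 tert-butyl (1R,2R,4aR,6R,8aS)-1,6-dimethyl-2-[(1E,3E)-penta-1,3-dien-1-yl]-1,2,4a,5,6,7,8,8a-octahydronaphthalene-1-carboxylate
Product: 18 (1R,2R,4aR,6R,8aS)-1,6-dimethyl-2-[(1E,3E)-penta-1,3-dien-1-yl]-1,2,4a,5,6,7,8,8a-octahydronaphthalene-1-carboxylic acid
Conditions: Me3SiOTf (2.0 equiv), 2,6-lutidine (3.0 equiv), CH2Cl2, 0 °C; aq. work-up
Reagents that add atoms: none
Why: Silyl triflate-mediated cleavage of the tert-butyl ester (loss of isobutene) under non-protic conditions spares the acid-sensitive diene.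

**Step 15**
Reactants: 18 (1R,2R,4aR,6R,8aS)-1,6-dimethyl-2-[(1E,3E)-penta-1,3-dien-1-yl]-1,2,4a,5,6,7,8,8a-octahydronaphthalene-1-carboxylic acid
Product: 20 S-tert-butyl 3-[(1R,2R,4aR,6R,8aS)-1,6-dimethyl-2-[(1E,3E)-penta-1,3-dien-1-yl]-1,2,4a,5,6,7,8,8a-octahydronaphthalen-1-yl]-3-oxopropanethioate, via acid chloride 19 (not isolated)
Conditions: 1-chloro-N,N,2-trimethylprop-1-en-1-amine (1.3 equiv), CH2Cl2, 0 → 25 °C; then added to CH3C(O)S-t-Bu (2.5 equiv)/LiN(SiMe3)2 (2.5 equiv), THF, −78 °C; aq. NH4Cl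
Reagents that add atoms: 1-chloro-N,N,2-trimethylprop-1-en-1-amine CC(C)=C(Cl)N(C)C (the chlorine of 19 only); S-tert-butyl ethanethioate CC(=O)SC(C)(C)C
Why: The acid chloride, formed under neutral conditions with the Ghosez chloroenamine, acylates the lithium enolate of the thioacetate in a crossed Claisen condensation, with the second equivalent of enolate deprotonating the product.

**Step 16**
Reactants: 20 S-tert-butyl 3-[(1R,2R,4aR,6R,8aS)-1,6-dimethyl-2-[(1E,3E)-penta-1,3-dien-1-yl]-1,2,4a,5,6,7,8,8a-octahydronaphthalen-1-yl]-3-oxopropanethioate; 21 methyl L-threoninate hydrochloride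
Product: 22 methyl (2S,3R)-2-{3-[(1R,2R,4aR,6R,8aS)-1,6-dimethyl-2-[(1E,3E)-penta-1,3-dien-1-yl]-1,2,4a,5,6,7,8,8a-octahydronaphthalen-1-yl]-3-oxopropanamido}-3-hydroxybutanoate
Conditions: AgOCOCF3 (1.2 equiv), Et3N (2.5 equiv), THF, 0 → 25 °C
Reagents that add atoms: none
Why: Silver-assisted aminolysis of the thioester (thiophilic activation) by the amino group, which is far more nucleophilic than the secondary hydroxyl, leaves all stereocentres untouched.

**Step 17**
Reactants: 22 methyl (2S,3R)-2-{3-[(1R,2R,4aR,6R,8aS)-1,6-dimethyl-2-[(1E,3E)-penta-1,3-dien-1-yl]-1,2,4a,5,6,7,8,8a-octahydronaphthalen-1-yl]-3-oxopropanamido}-3-hydroxybutanoate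
Product: 23 (5S)-3-{[(1R,2R,4aR,6R,8aS)-1,6-dimethyl-2-[(1E,3E)-penta-1,3-dien-1-yl]-1,2,4a,5,6,7,8,8a-octahydronaphthalen-1-yl]carbonyl}-4-hydroxy-5-[(1R)-1-hydroxyethyl]-1,5-dihydro-2H-pyrrol-2-one
Conditions: NaOMe (2.5 equiv), MeOH, 25 °C, 30 min; then 1 M HCl
Reagents that add atoms: none
Why: Lacey–Dieckmann cyclisation of the β-keto amide onto the methyl ester gives the 3-acyltetramic acid, and the short reaction time at 25 °C preserves both threonine-derived stereocentres.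

**Compound list**
1 | (R)-epichlorohydrin, (2R)-2-(chloromethyl)oxirane | ClC[C@H]1CO1 | starting material
2 | di-tert-butyl malonate | CC(C)(C)OC(=O)CC(=O)OC(C)(C)C | starting material
3 | tert-butyl (1R,5R)-2-oxo-3-oxabicyclo[3.1.0]hexane-1-carboxylate | O=C1OC[C@@H]2C[C@]12C(=O)OC(C)(C)C | intermediate
4 | tert-butyl (4R)-2-oxo-4-(prop-2-en-1-yl)oxolane-3-carboxylate (both C3 epimers) | C=CC[C@H]1COC(=O)C1C(=O)OC(C)(C)C | intermediate
5 | tert-butyl (3S,4R)-3-methyl-2-oxo-4-(prop-2-en-1-yl)oxolane-3-carboxylate (methyl trans to allyl) | C=CC[C@H]1COC(=O)[C@@]1(C)C(=O)OC(C)(C)C | intermediate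
6 | tert-butyl (3S,4R)-3-methyl-2-oxo-4-(2-oxoethyl)oxolane-3-carboxylate | O=CC[C@H]1COC(=O)[C@@]1(C)C(=O)OC(C)(C)C | intermediate
7 | tert-butyl (3S,4R)-4-(2-hydroxybut-3-en-1-yl)-3-methyl-2-oxooxolane-3-carboxylate (both carbinol epimers) | C=CC(O)C[C@H]1COC(=O)[C@@]1(C)C(=O)OC(C)(C)C | intermediate
8 | tert-butyl (3S,4R)-2-hydroxy-4-(2-hydroxybut-3-en-1-yl)-3-methyloxolane-3-carboxylate (lactol, both anomers) | C=CC(O)C[C@H]1COC(O)[C@@]1(C)C(=O)OC(C)(C)C | intermediate
9 | tert-butyl (2R,3E,5E)-2-[(2R)-1,4-dihydroxyhex-5-en-2-yl]-2-methylhepta-3,5-dienoate | C/C=C/C=C/[C@@](C)(C(=O)OC(C)(C)C)[C@H](CO)CC(O)C=C | intermediate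
10 | tert-butyl (2R,3E,5E)-2-[(2R)-1-hydroxy-4-oxohex-5-en-2-yl]-2-methylhepta-3,5-dienoate | C/C=C/C=C/[C@@](C)(C(=O)OC(C)(C)C)[C@H](CO)CC(=O)C=C | intermediate
11 | tert-butyl (1R,2R,4aR,6S,8aS)-2-(hydroxymethyl)-1,6-dimethyl-4-oxo-1,2,3,4,4a,5,6,8a-octahydronaphthalene-1-carboxylate (cis-fused) | OC[C@@H]1CC(=O)[C@@H]2C[C@H](C)C=C[C@@H]2[C@@]1(C)C(=O)OC(C)(C)C | intermediate
12 | tert-butyl (1R,2R,4aS,6S,8aS)-2-(hydroxymethyl)-1,6-dimethyl-4-oxo-1,2,3,4,4a,5,6,8a-octahydronaphthalene-1-carboxylate (trans-fused) | OC[C@@H]1CC(=O)[C@H]2C[C@H](C)C=C[C@@H]2[C@@]1(C)C(=O)OC(C)(C)C | intermediate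
13 | tert-butyl (1R,2R,4aS,6R,8aS)-2-(hydroxymethyl)-1,6-dimethyl-4-oxodecahydronaphthalene-1-carboxylate | OC[C@@H]1CC(=O)[C@H]2C[C@H](C)CC[C@@H]2[C@@]1(C)C(=O)OC(C)(C)C | intermediate
14 | tert-butyl (1R,2R,4aS,6R,8aS)-2-formyl-1,6-dimethyl-4-oxodecahydronaphthalene-1-carboxylate | O=C[C@@H]1CC(=O)[C@H]2C[C@H](C)CC[C@@H]2[C@@]1(C)C(=O)OC(C)(C)C | intermediate
15 | tert-butyl (1S,2S,4aS,6R,8aS)-1,6-dimethyl-4-oxo-2-[(1E,3E)-penta-1,3-dien-1-yl]decahydronaphthalene-1-carboxylate | C/C=C/C=C/[C@@H]1CC(=O)[C@H]2C[C@H](C)CC[C@@H]2[C@@]1(C)C(=O)OC(C)(C)C | intermediate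
16 | tert-butyl (1S,2S,4aS,6R,8aS)-1,6-dimethyl-4-[2-(4-methylbenzenesulfonyl)hydrazinylidene]-2-[(1E,3E)-penta-1,3-dien-1-yl]decahydronaphthalene-1-carboxylate | C/C=C/C=C/[C@@H]1CC(=NNS(=O)(=O)c3ccc(C)cc3)[C@H]2C[C@H](C)CC[C@@H]2[C@@]1(C)C(=O)OC(C)(C)C | intermediate
17 | tert-butyl (1R,2R,4aR,6R,8aS)-1,6-dimethyl-2-[(1E,3E)-penta-1,3-dien-1-yl]-1,2,4a,5,6,7,8,8a-octahydronaphthalene-1-carboxylate | C/C=C/C=C/[C@@H]1C=C[C@H]2C[C@H](C)CC[C@@H]2[C@@]1(C)C(=O)OC(C)(C)C | intermediate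
18 | (1R,2R,4aR,6R,8aS)-1,6-dimethyl-2-[(1E,3E)-penta-1,3-dien-1-yl]-1,2,4a,5,6,7,8,8a-octahydronaphthalene-1-carboxylic acid | C/C=C/C=C/[C@@H]1C=C[C@H]2C[C@H](C)CC[C@@H]2[C@@]1(C)C(=O)O | intermediate
19 | (1R,2R,4aR,6R,8aS)-1,6-dimethyl-2-[(1E,3E)-penta-1,3-dien-1-yl]-1,2,4a,5,6,7,8,8a-octahydronaphthalene-1-carbonyl chloride | C/C=C/C=C/[C@@H]1C=C[C@H]2C[C@H](C)CC[C@@H]2[C@@]1(C)C(Cl)=O | intermediate
20 | S-tert-butyl 3-[(1R,2R,4aR,6R,8aS)-1,6-dimethyl-2-[(1E,3E)-penta-1,3-dien-1-yl]-1,2,4a,5,6,7,8,8a-octahydronaphthalen-1-yl]-3-oxopropanethioate | C/C=C/C=C/[C@@H]1C=C[C@H]2C[C@H](C)CC[C@@H]2[C@@]1(C)C(=O)CC(=O)SC(C)(C)C | intermediate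
21 | methyl L-threoninate hydrochloride, methyl (2S,3R)-2-amino-3-hydroxybutanoate hydrochloride | Cl.COC(=O)[C@@H](N)[C@@H](C)O | starting material
22 | methyl (2S,3R)-2-{3-[(1R,2R,4aR,6R,8aS)-1,6-dimethyl-2-[(1E,3E)-penta-1,3-dien-1-yl]-1,2,4a,5,6,7,8,8a-octahydronaphthalen-1-yl]-3-oxopropanamido}-3-hydroxybutanoate | C/C=C/C=C/[C@@H]1C=C[C@H]2C[C@H](C)CC[C@@H]2[C@@]1(C)C(=O)CC(=O)N[C@@H]([C@@H](C)O)C(=O)OC | intermediate
23 | (5S)-3-{[(1R,2R,4aR,6R,8aS)-1,6-dimethyl-2-[(1E,3E)-penta-1,3-dien-1-yl]-1,2,4a,5,6,7,8,8a-octahydronaphthalen-1-yl]carbonyl}-4-hydroxy-5-[(1R)-1-hydroxyethyl]-1,5-dihydro-2H-pyrrol-2-one | C/C=C/C=C/[C@@H]1C=C[C@H]2C[C@H](C)CC[C@@H]2[C@@]1(C)C(=O)C1=C(O)[C@H]([C@@H](C)O)NC1=O | target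

**Step count**
Total: 17 steps. Longest linear sequence: 17 steps (1 → 23); 21 is bought.

**Three steps most likely to fail**

Step 7 (Wittig on the lactol). The open form is an α-formyl ester on a quaternary carbon, so the lactolate can lose the formyl carbon by retro-Claisen cleavage, and the neopentyl aldehyde is hindered. The fallback sets out from 7 and avoids any free alkoxide next to the aldehyde. The secondary alcohol is silylated (t-BuMe2SiCl, imidazole) to the silyl ether F1. LiBH4 reduces only the lactone to the diol F2. t-BuPh2SiCl takes the less hindered primary hydroxyl to give the mono-silyl ether F3. Dess–Martin oxidation of the neopentyl alcohol gives the aldehyde F4. Julia–Kocienski olefination with (E)-but-2-enyl 1-phenyl-1H-tetrazol-5-yl sulfone and KN(SiMe3)2 gives the diene F5. Bu4NF removes both silyl groups and the route is rejoined at 9.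

Step 11 (Wittig on aldehyde 14). The aldehyde is hindered and epimerisable at C2, and the basic ylide gives E/Z mixtures. The fallback sets out from 14 and builds the diene in two non-basic stages. The stabilised ylide Ph3P=CHCHO gives the (E)-enal F6. Takai–Utimoto ethylidenation (CrCl2, CH3CHI2), which is aldehyde-selective and E-selective, then gives the E,E-diene and rejoins the route at 15.

Step 15 (acylation with a very hindered acid chloride). Attack at the neopentyl carbonyl may be too slow. The fallback sets out from 17 and makes the same bond by an aldol reaction instead. LiAlH4 reduces the ester to the neopentyl alcohol F7. Dess–Martin oxidation gives the aldehyde F8. The lithium enolate of S-tert-butyl thioacetate adds to give the β-hydroxy thioester F9. A second Dess–Martin oxidation rejoins the route at 20.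

**Further compounds**
F1 | step 7 | tert-butyl (3S,4R)-4-[2-(tert-butyldimethylsilyloxy)but-3-en-1-yl]-3-methyl-2-oxooxolane-3-carboxylate | C=CC(O[Si](C)(C)C(C)(C)C)C[C@H]1COC(=O)[C@@]1(C)C(=O)OC(C)(C)C
F2 | step 7 | tert-butyl (2S,3R)-5-(tert-butyldimethylsilyloxy)-2,3-bis(hydroxymethyl)-2-methylhept-6-enoate | OC[C@@](C)(C(=O)OC(C)(C)C)[C@H](CO)CC(O[Si](C)(C)C(C)(C)C)C=C
F3 | step 7 | tert-butyl (2S,3R)-5-(tert-butyldimethylsilyloxy)-3-[(tert-butyldiphenylsilyloxy)methyl]-2-(hydroxymethyl)-2-methylhept-6-enoate | OC[C@@](C)(C(=O)OC(C)(C)C)[C@H](CO[Si](c1ccccc1)(c1ccccc1)C(C)(C)C)CC(O[Si](C)(C)C(C)(C)C)C=C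
F4 | step 7 | tert-butyl (2S,3R)-5-(tert-butyldimethylsilyloxy)-3-[(tert-butyldiphenylsilyloxy)methyl]-2-formyl-2-methylhept-6-enoate | O=C[C@@](C)(C(=O)OC(C)(C)C)[C@H](CO[Si](c1ccccc1)(c1ccccc1)C(C)(C)C)CC(O[Si](C)(C)C(C)(C)C)C=C
F5 | step 7 | tert-butyl (2R,3E,5E)-2-[(2R)-4-(tert-butyldimethylsilyloxy)-1-(tert-butyldiphenylsilyloxy)hex-5-en-2-yl]-2-methylhepta-3,5-dienoate | C/C=C/C=C/[C@@](C)(C(=O)OC(C)(C)C)[C@H](CO[Si](c1ccccc1)(c1ccccc1)C(C)(C)C)CC(O[Si](C)(C)C(C)(C)C)C=C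
F6 | step 11 | tert-butyl (1S,2S,4aS,6R,8aS)-1,6-dimethyl-4-oxo-2-[(1E)-3-oxoprop-1-en-1-yl]decahydronaphthalene-1-carboxylate | O=C/C=C/[C@@H]1CC(=O)[C@H]2C[C@H](C)CC[C@@H]2[C@@]1(C)C(=O)OC(C)(C)C
F7 | step 15 | [(1R,2R,4aR,6R,8aS)-1,6-dimethyl-2-[(1E,3E)-penta-1,3-dien-1-yl]-1,2,4a,5,6,7,8,8a-octahydronaphthalen-1-yl]methanol | C/C=C/C=C/[C@@H]1C=C[C@H]2C[C@H](C)CC[C@@H]2[C@@]1(C)CO
F8 | step 15 | (1R,2R,4aR,6R,8aS)-1,6-dimethyl-2-[(1E,3E)-penta-1,3-dien-1-yl]-1,2,4a,5,6,7,8,8a-octahydronaphthalene-1-carbaldehyde | C/C=C/C=C/[C@@H]1C=C[C@H]2C[C@H](C)CC[C@@H]2[C@@]1(C)C=O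
F9 | step 15 | S-tert-butyl 3-[(1R,2R,4aR,6R,8aS)-1,6-dimethyl-2-[(1E,3E)-penta-1,3-dien-1-yl]-1,2,4a,5,6,7,8,8a-octahydronaphthalen-1-yl]-3-hydroxypropanethioate (both carbinol epimers) | C/C=C/C=C/[C@@H]1C=C[C@H]2C[C@H](C)CC[C@@H]2[C@@]1(C)C(O)CC(=O)SC(C)(C)C
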